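**Assumption:** the target is taken exactly as drawn, i.e. (1R,7S,8R,10S) in guaiane numbering with a (Z)-2-methylbut-2-enoate (angelate) on O8. Guaiane numbering is used for atom labels: five-membered ring C1–C5 (C3=O, C4=C5, C15 methyl on C4); seven-membered ring C1, C5–C10 (C8–O-angelate, C7–C11Me2OAc, C14 methyl on C10).

## Retrosynthetic overview

1. Torilin (24) ⇐ torilolone (21, the 8,11-diol) by C8-OH angeloylation, then C11-OH acetylation.
2. Five-membered ring (formed last): C4=C5 by intramolecular aldol condensation of 1,4-diketone 20; its 2-oxobutyl arm comes from Mukaiyama–Michael/Nef reaction of 2-nitrobut-1-ene (16) with enol silane 19.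
3. Seven-membered ring (formed first): C1=C5 by silyl enol ether–ene ring-closing metathesis of acyclic diene 18.
4. C8–C9 bond: Felkin addition of the "north" fragment 13 (C9, C10, C1; from (S)-Roche ester) to the "south" keto-aldehyde 7 (C5–C8, C11–C13; from prenol).
5. Stereocentres: C7 from Sharpless epoxidation plus SN2 opening, C10 from the chiral pool, C8 by Felkin control, C1 by equilibration in the aldol step.

## Route

### South fragment (steps 1–5)

**Step 1**
Reactants: 1, prenol (3-methylbut-2-en-1-ol)
Product: 2, (R)-(3,3-dimethyloxiran-2-yl)methanol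
Conditions: Ti(OiPr)4 (10 mol%), D-(−)-DET (12 mol%), t-BuOOH, 4 Å MS, CH2Cl2, −20 °C
Reagents that add atoms: tert-butyl hydroperoxide, CC(C)(C)OO (epoxide O)
Why: Sharpless asymmetric epoxidation; D-(−)-tartrate gives the (2R)-epoxide (the enantiomer of the 2S product from L-(+)-tartrate), which fixes the future C7.

**Step 2**
Reactants: 2; 3, 2-methylallylmagnesium chloride
Product: 4, (2S)-3-methyl-2-(2-methylprop-2-en-1-yl)butane-1,3-diol
Conditions: 3 (3 equiv), CuI (10 mol%), THF, −40 → 0 °C
Reagents that add atoms: 2-methylallylmagnesium chloride (3), C=C(C)C[Mg]Cl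
Why: Cu-catalysed SN2 epoxide opening by the allylic Grignard at the secondary carbon (the gem-dimethyl carbon is blocked) with inversion sets C7; the methallyl group is a masked acetonyl unit.

**Step 3**
Reactants: 4
Product: 5, bis-TES ether of 4
Conditions: TESOTf (2.5 equiv), 2,6-lutidine, CH2Cl2, −78 → 0 °C
Reagents that add atoms: triethylsilyl triflate, CC[Si](CC)(CC)OS(=O)(=O)C(F)(F)F
Why: the silyl triflate silylates both the primary and the tertiary OH; the tertiary OTES is bulky and non-chelating, as needed for step 13.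

**Step 4**
Reactants: 5
Product: 6, (4S)-5-methyl-5-(triethylsilyloxy)-4-[(triethylsilyloxy)methyl]hexan-2-one
Conditions: O3, CH2Cl2, −78 °C; then PPh3
Reagents that add atoms: ozone, [O-][O+]=O
Why: ozonolysis of the only alkene (1,1-disubstituted) unmasks the C5 methyl ketone; silyl ethers are inert.

**Step 5**
Reactants: 6
Product: 7, (2R)-4-oxo-2-[2-(triethylsilyloxy)propan-2-yl]pentanal
Conditions: (COCl)2, DMSO, CH2Cl2, −78 → −40 °C; then Et3N, −78 → 0 °C; used crude
Reagents that add atoms: none
Why: direct Swern oxidation cleaves and oxidises the primary TES ether selectively (the tertiary OTES cannot oxidise), and low temperature protects the α-stereocentre.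

### North fragment (steps 6–10)

**Step 6**
Reactants: 8, methyl (S)-3-hydroxy-2-methylpropanoate ((S)-Roche ester)
Product: 9, methyl (S)-3-(tert-butyldimethylsilyloxy)-2-methylpropanoate
Conditions: TBSCl, imidazole, CH2Cl2, 0 °C → rt
Reagents that add atoms: TBSCl, CC(C)(C)[Si](C)(C)Cl
Why: standard silylation of the primary alcohol; the stereocentre (future C10) is untouched.

**Step 7**
Reactants: 9
Product: 10, (S)-3-(tert-butyldimethylsilyloxy)-2-methylpropanal
Conditions: DIBAL-H (1.1 equiv), CH2Cl2, −78 °C; used crude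
Reagents that add atoms: none
Why: DIBAL half-reduction stops at the aldehyde through the stable tetrahedral aluminate at −78 °C; immediate use avoids α-epimerisation.

**Step 8**
Reactants: 10
Product: 11, (R)-tert-butyldimethyl[(2-methylbut-3-en-1-yl)oxy]silane
Conditions: Ph3PCH3Br, KHMDS, THF, −78 → 0 °C
Reagents that add atoms: methyltriphenylphosphonium bromide, C[P+](c1ccccc1)(c1ccccc1)c1ccccc1.[Br-]
Why: Wittig methylenation with a non-stabilised ylide at low temperature installs the vinyl group (C1) without epimerising C10.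

**Step 9**
Reactants: 11
Product: 12, (2R)-2-methylbut-3-en-1-ol
Conditions: TBAF, THF, 0 °C → rt; distil
Reagents that add atoms: none
Why: fluoride-mediated desilylation; nothing else in the molecule is affected.

**Step 10**
Reactants: 12
Product: 13, (3R)-4-bromo-3-methylbut-1-ene
Conditions: CBr4, PPh3, CH2Cl2, 0 °C; distil
Reagents that add atoms: carbon tetrabromide, BrC(Br)(Br)Br
Why: Appel bromination is SN2 at the primary carbon, so the adjacent stereocentre is unchanged.

### Nitroalkene (steps 11–12)

**Step 11**
Reactants: 14, 1-nitropropane (excess)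
Product: 15, 2-nitrobutan-1-ol (racemic)
Conditions: aq. HCHO (0.9 equiv), cat. NaOH, EtOH, rt
Reagents that add atoms: formaldehyde, C=O
Why: Henry (nitroaldol) reaction; excess nitroalkane suppresses double hydroxymethylation.

**Step 12**
Reactants: 15
Product: 16, 2-nitrobut-1-ene
Conditions: phthalic anhydride, 150–180 °C, distil out under reduced pressure; use fresh
Reagents that add atoms: none
Why: thermal dehydration of the β-nitro alcohol via its phthalate half-ester gives the nitroalkene, removed by distillation as it forms.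

### Union and endgame (steps 13–19)

**Step 13**
Reactants: 13; 7
Product: 17, (4S,5R,7S)-5-hydroxy-7-methyl-4-[2-(triethylsilyloxy)propan-2-yl]non-8-en-2-one
Conditions: 13, Mg, THF, rt; ClTi(OiPr)3, −78 → −40 °C; then 7, −78 → −20 °C
Reagents that add atoms: none
Why: a Reetz-type alkyltitanium triisopropoxide adds to the aldehyde but not the methyl ketone, and non-chelated Felkin–Anh attack anti to the bulky CMe2OTES group gives the 7,8-syn alcohol (C8 R).

**Step 14**
Reactants: 17
Product: 18, (4S,5R,7S)-7-methyl-2,5-bis(triethylsilyloxy)-4-[2-(triethylsilyloxy)propan-2-yl]nona-1,8-diene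
Conditions: LDA (2.3 equiv), THF, −78 °C; TESCl (3 equiv), DMPU, −78 → 0 °C
Reagents that add atoms: chlorotriethylsilane, CC[Si](CC)(CC)Cl
Why: kinetic deprotonation of the methyl ketone at CH3 and O-silylation of both enolate and alkoxide give the terminal silyl enol ether and the C8 OTES ether in one operation.

**Step 15**
Reactants: 18
Product: 19, (3S,5R,6S)-3-methyl-1,5-bis(triethylsilyloxy)-6-[2-(triethylsilyloxy)propan-2-yl]cyclohept-1-ene
Conditions: Grubbs II (10 mol%), PhMe (2 mM), 70 °C
Reagents that add atoms: none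
Why: silyl enol ether–ene ring-closing metathesis (initiation at the vinyl group, closure onto the 1,1-disubstituted enol ether, loss of ethylene) forms the seven-membered ring and a regiodefined C5=C1 enol silane.

**Step 16**
Reactants: 19; 16
Product: 20, (2R,3S,5R,6S)-5-hydroxy-6-(2-hydroxypropan-2-yl)-3-methyl-2-(2-oxobutyl)cycloheptan-1-one
Conditions: 16, SnCl4, CH2Cl2, −78 °C; then 1 M HCl, THF, rt; used crude
Reagents that add atoms: 2-nitrobut-1-ene (16), C=C(CC)[N+](=O)[O-]; water, O (carbonyl O from Nef hydrolysis)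
Why: Lewis-acid Mukaiyama–Michael addition of the enol silane to the nitroalkene occurs at C1 anti to the C10 methyl, and acidic Nef hydrolysis of the nitronate gives the 1,4-diketone while removing the TES ethers.

**Step 17**
Reactants: 20
Product: 21, torilolone, (1R,7S,8R,10S)-8,11-dihydroxyguai-4-en-3-one
Conditions: KOH, MeOH, 50 °C
Reagents that add atoms: none
Why: intramolecular aldol condensation (C4 enolate onto the C5 ketone, then dehydration) closes the cyclopentenone; C1 is epimerisable and settles as the more stable epimer with C2 trans to the C10 methyl (1R).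

**Step 18**
Reactants: 21; 22, angelic acid
Product: 23, 8-O-angeloyltorilolone
Conditions: 22, 2,4,6-Cl3C6H2COCl, Et3N, PhMe, rt; then 21, 80 °C (no DMAP)
Reagents that add atoms: angelic acid (22), C/C=C(/C)C(=O)O
Why: Yamaguchi mixed-anhydride esterification without a nucleophilic catalyst acylates the secondary C8-OH (the tertiary OH is inert) and avoids angelate-to-tiglate isomerisation.

**Step 19**
Reactants: 23
Product: 24, torilin
Conditions: Ac2O, DMAP, Et3N, CH2Cl2, rt → 40 °C
Reagents that add atoms: acetic anhydride, CC(=O)OC(C)=O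
Why: DMAP-catalysed (Steglich-type) acetylation of the remaining tertiary alcohol; the enone and angelate tolerate these mild conditions.

## Compound list

1 | prenol | CC(C)=CCO | starting material
2 | (R)-(3,3-dimethyloxiran-2-yl)methanol | OC[C@H]1OC1(C)C | intermediate
3 | 2-methylallylmagnesium chloride | C=C(C)C[Mg]Cl | starting material
4 | (2S)-3-methyl-2-(2-methylprop-2-en-1-yl)butane-1,3-diol | C=C(C)C[C@@H](CO)C(C)(C)O | intermediate
5 | bis-TES ether of 4 | C=C(C)C[C@@H](CO[Si](CC)(CC)CC)C(C)(C)O[Si](CC)(CC)CC | intermediate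
6 | (4S)-5-methyl-5-(triethylsilyloxy)-4-[(triethylsilyloxy)methyl]hexan-2-one | CC(=O)C[C@@H](CO[Si](CC)(CC)CC)C(C)(C)O[Si](CC)(CC)CC | intermediate
7 | (2R)-4-oxo-2-[2-(triethylsilyloxy)propan-2-yl]pentanal | CC(=O)C[C@@H](C=O)C(C)(C)O[Si](CC)(CC)CC | intermediate
8 | methyl (S)-3-hydroxy-2-methylpropanoate | OC[C@H](C)C(=O)OC | starting material
9 | methyl (S)-3-(TBS-oxy)-2-methylpropanoate | CC(C)(C)[Si](C)(C)OC[C@H](C)C(=O)OC | intermediate
10 | (S)-3-(TBS-oxy)-2-methylpropanal | CC(C)(C)[Si](C)(C)OC[C@H](C)C=O | intermediate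
11 | (R)-tert-butyldimethyl[(2-methylbut-3-en-1-yl)oxy]silane | CC(C)(C)[Si](C)(C)OC[C@H](C)C=C | intermediate
12 | (2R)-2-methylbut-3-en-1-ol | OC[C@H](C)C=C | intermediate
13 | (3R)-4-bromo-3-methylbut-1-ene | BrC[C@H](C)C=C | intermediate
14 | 1-nitropropane | CCC[N+](=O)[O-] | starting material
15 | 2-nitrobutan-1-ol (racemic) | CCC(CO)[N+](=O)[O-] | intermediate
16 | 2-nitrobut-1-ene | C=C(CC)[N+](=O)[O-] | intermediate
17 | (4S,5R,7S)-5-hydroxy-7-methyl-4-[2-(triethylsilyloxy)propan-2-yl]non-8-en-2-one | CC(=O)C[C@@H]([C@H](O)C[C@H](C)C=C)C(C)(C)O[Si](CC)(CC)CC | intermediate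
18 | (4S,5R,7S)-7-methyl-2,5-bis(triethylsilyloxy)-4-[2-(triethylsilyloxy)propan-2-yl]nona-1,8-diene | C=C(O[Si](CC)(CC)CC)C[C@@H]([C@H](O[Si](CC)(CC)CC)C[C@H](C)C=C)C(C)(C)O[Si](CC)(CC)CC | intermediate
19 | (3S,5R,6S)-3-methyl-1,5-bis(triethylsilyloxy)-6-[2-(triethylsilyloxy)propan-2-yl]cyclohept-1-ene | CC[Si](CC)(CC)O[C@@H]1C[C@H](C)C=C(O[Si](CC)(CC)CC)C[C@@H]1C(C)(C)O[Si](CC)(CC)CC | intermediate
20 | (2R,3S,5R,6S)-5-hydroxy-6-(2-hydroxypropan-2-yl)-3-methyl-2-(2-oxobutyl)cycloheptan-1-one | O[C@@H]1C[C@H](C)[C@@H](CC(=O)CC)C(=O)C[C@@H]1C(C)(C)O | intermediate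
21 | torilolone, (1R,7S,8R,10S)-8,11-dihydroxyguai-4-en-3-one | O[C@@H]1C[C@H](C)[C@H]2CC(=O)C(C)=C2C[C@@H]1C(C)(C)O | intermediate
22 | angelic acid, (Z)-2-methylbut-2-enoic acid | C/C=C(/C)C(=O)O | starting material
23 | 8-O-angeloyltorilolone | C/C=C(/C)C(=O)O[C@@H]1C[C@H](C)[C@H]2CC(=O)C(C)=C2C[C@@H]1C(C)(C)O | intermediate
24 | torilin | C/C=C(/C)C(=O)O[C@@H]1C[C@H](C)[C@H]2CC(=O)C(C)=C2C[C@@H]1C(C)(C)OC(C)=O | target

## Summary

**Total step count:** 19 (south fragment 5, north fragment 5, nitroalkene 2, union and endgame 7).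

**Longest linear sequence:** 12 steps (steps 1–5 then 13–19; the Roche-ester branch, steps 6–10 then 13–19, is equally long).

**Steps most likely to fail, with fallbacks:**

1. **Step 13** (chemoselective, Felkin-selective alkyltitanium addition to the hindered, epimerisable γ-keto aldehyde 7). Fallback: form C7–C8 by an Evans boron syn-aldol instead. Use (S)-4-benzyl-3-(4,4-ethylenedioxypentanoyl)oxazolidin-2-one with (S)-3-methylpent-4-enal (from 13 via cyanide displacement and DIBAL), then build C11 from the acyl carbon (imide → methyl ester → 2 MeMgBr). The auxiliary then sets C7 and C8 together.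

2. **Step 15** (RCM onto a 1,1-disubstituted silyl enol ether). Fallback: reach the same enol silane 19 through an enone. Use an allyl nucleophile instead of 13 and carry C5 as a vinyl ketone; enone RCM then gives the cyclohept-2-enone (C5=O, C1=C10). Copper/chiral-phosphoramidite-catalysed conjugate addition of a methyl nucleophile with TESCl trapping installs C10-Me and delivers 19.

3. **Step 16** (Lewis-acid nitroalkene Michael/Nef on a hindered enol silane bearing acid-labile groups). Fallback: cleave 19 to the regiodefined lithium enolate (MeLi), alkylate at C1 with 1-bromo-2-butyne, and hydrate the alkyne with Au(I) or Hg(II) (carbonyl-assisted) to the same 1,4-diketone. The silyl ethers are then kept through the aldol and removed with HF·pyridine.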